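**Retrosynthetic overview**

1. The target is traced back (C1=C10 epoxidation, C3 isobutyrate, C8 (2S,3S)-epoxyangelate, C13 by Mannich methylenation) to the ten-membered ketone 27, with 8β-OH coming from C8=O.
2. Key disconnection: the ten-membered carbocycle of 27 (O=C8–C9H2–C10(CH3)=C1H) comes from the eight-membered silyl enol ether 20 (C8=C1) and allyl but-2-ynoate (C9, C10, C14). A [2+2] gives a bicyclo[6.2.0]decene; conrotatory 4π opening of the C8–C1 bond then expands the ring from 8 to 10 atoms.
3. Enabling feature: in the ten-membered ring the oxygenated C8 is linked through C9H2 to the E-trisubstituted C10(Me)=C1 olefin (a β,γ-unsaturated ketone array). C9–C10 is therefore an alkyne inserted into the C8–C1 bond of a cyclooctanone, and the O-donor on C8 rotates outward on ring opening, which fixes 1(10)E.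
4. Eight-membered ring: Ni/Cr closure of C3–C4 from a (Z)-vinyl iodide aldehyde (fixes 4Z); C3 by CBS reduction; C6 from (S)-5-(hydroxymethyl)butenolide; C7 by trans conjugate addition of a dithiane anion (C8).
5. Ring order: γ-lactone (step 3) → cyclooctene (step 8) → cyclobutene (transient) → cyclodecadiene (step 15) → C1/C10 oxirane (step 25); the side-chain oxirane comes from a Sharpless epoxidation.

Key step: step 15

Remark: atoms carry the germacrane numbers of the target (ring C1–C10, lactone C11–C13, C14 on C10, C15 on C4; H-7 is α); compounds 1, 2, 5, 21, 22 and 29 are assumed to be commercially available.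

**Route**

Step 1
Reactants: 1 1,3-dithiane; 2 2-(2-bromoethyl)-1,3-dioxolane
Product: 4 2-[2-(1,3-dioxolan-2-yl)ethyl]-1,3-dithiane, via 2-lithio-1,3-dithiane 3 (not isolated)
Conditions: n-BuLi, THF, −30 °C; then 2, −78 °C to rt
Reagents that add atoms: none
Why: Corey–Seebach alkylation (SN2 of the lithiodithiane on the primary bromide) should give the C8 acyl-anion equivalent carrying C1–C3 with C3 masked as a dioxolane; no stereocentre is formed.

Step 2
Reactants: 5 (S)-5-(hydroxymethyl)furan-2(5H)-one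
Product: 6 (S)-5-[(tert-butyldiphenylsilyloxy)methyl]furan-2(5H)-one
Conditions: TBDPSCl, imidazole, CH2Cl2, 0 °C to rt
Reagents that add atoms: tert-butyl(chloro)diphenylsilane (TBDPSCl), CC(C)(C)[Si](Cl)(c1ccccc1)c1ccccc1
Why: Standard silylation of the primary alcohol; the bulky silyl ether later shields one face of the butenolide, and the existing stereocentre (C6 of the target) is untouched.

Step 3
Reactants: 4 2-[2-(1,3-dioxolan-2-yl)ethyl]-1,3-dithiane; 6 (S)-5-[(tert-butyldiphenylsilyloxy)methyl]furan-2(5H)-one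
Product: 9 (4S,5S)-5-[(tert-butyldiphenylsilyloxy)methyl]-4-{2-[2-(1,3-dioxolan-2-yl)ethyl]-1,3-dithian-2-yl}dihydrofuran-2(3H)-one, via lithiated dithiane 7 (not isolated), via lithium enolate 8 (not isolated)
Conditions: 4, n-BuLi, THF, −25 °C; HMPA, −78 °C; then 6; AcOH quench at −78 °C
Reagents that add atoms: none
Why: Michael addition of a 2-lithio-1,3-dithiane (Corey–Seebach acyl anion equivalent) to the butenolide, 1,4-selective in THF/HMPA, should occur anti to the C6 CH2OTBDPS group and so set C7 (trans lactone, H-6β/H-7α) before the enolate is protonated at C11.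

Step 4
Reactants: 9 trans-lactone silyl ether
Product: 10 (4S,5S)-4-{2-[2-(1,3-dioxolan-2-yl)ethyl]-1,3-dithian-2-yl}-5-(hydroxymethyl)dihydrofuran-2(3H)-one
Conditions: TBAF, AcOH, THF, 0 °C to rt
Reagents that add atoms: none
Why: Buffered fluoride desilylation should free the primary alcohol without opening or translactonising the γ-lactone; the acetal and dithiane are inert.

Step 5
Reactants: 10 hydroxymethyl lactone
Product: 11 (2S,3S)-3-{2-[2-(1,3-dioxolan-2-yl)ethyl]-1,3-dithian-2-yl}-5-oxotetrahydrofuran-2-carbaldehyde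
Conditions: (COCl)2, DMSO, CH2Cl2, −78 °C; i-Pr2NEt, −78 to −20 °C
Reagents that add atoms: none
Why: Swern oxidation does not oxidise the dithiane sulfur, and low temperature with a hindered base should avoid epimerisation of the α-oxygenated aldehyde (C6).

Step 6
Reactants: 11 lactone aldehyde
Product: 12 (4S,5S)-4-{2-[2-(1,3-dioxolan-2-yl)ethyl]-1,3-dithian-2-yl}-5-[(Z)-2-iodoprop-1-en-1-yl]dihydrofuran-2(3H)-one
Conditions: EtPPh3I, n-BuLi, THF, rt; I2, −78 °C; NaHMDS, −20 °C; then 11, −78 °C
Reagents that add atoms: ethyltriphenylphosphonium iodide, CC[P+](c1ccccc1)(c1ccccc1)c1ccccc1.[I-]; iodine, II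
Why: Stork–Zhao olefination with the α-iodo ylide should give the (Z)-2-iodoalkene (I cis to C6), which fixes the 4Z geometry because the C4–I bond becomes the C4–C3 bond.

Step 7
Reactants: 12 (Z)-vinyl iodide acetal
Product: 13 3-{2-[(2S,3S)-2-((Z)-2-iodoprop-1-en-1-yl)-5-oxotetrahydrofuran-3-yl]-1,3-dithian-2-yl}propanal
Conditions: AcOH/H2O/THF, 45 °C
Reagents that add atoms: water, O
Why: Acid-catalysed acetal hydrolysis should unmask the C3 aldehyde, while the dithiane, vinyl iodide and lactone are stable to aqueous acetic acid.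

Step 8
Reactants: 13 iodo aldehyde
Product: 14 cyclooctene lactone with 3-OH (both epimers) and C8 dithiane
Conditions: CrCl2 (excess), NiCl2 (cat.), DMSO–THF, rt, slow addition at high dilution
Reagents that add atoms: none
Why: Intramolecular Nozaki–Hiyama–Kishi reaction: the alkenylchromium formed with retention of the Z geometry should add only to the aldehyde and close the eight-membered ring (C3–C4), helped by the quaternary dithiane carbon and the trans lactone; C3 is left unselective because it is oxidised next.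

Step 9
Reactants: 14 cyclooctenol lactone (C3 epimers)
Product: 15 cyclooctenone lactone (3-oxo; 4Z; C8 dithiane)
Conditions: MnO2, CH2Cl2, rt
Reagents that add atoms: none
Why: MnO2 oxidises allylic alcohols selectively, so both C3 epimers should converge on the cis-cyclooctenone without oxidation at sulfur.

Step 10
Reactants: 15 cyclooctenone lactone
Product: 16 (3S)-3β-hydroxy cyclooctene lactone (C8 dithiane)
Conditions: (R)-Me-CBS, catecholborane, toluene, −78 °C
Reagents that add atoms: none
Why: Corey–Bakshi–Shibata 1,2-reduction under reagent control: with the α-methyl alkenyl side (C4) as the large and C2H2 as the small group, the (R)-oxazaborolidine should deliver hydride to give the (3S) allylic alcohol (3β-OH).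

Step 11
Reactants: 16 (3S)-allylic alcohol
Product: 17 3β-(tert-butyldimethylsilyloxy) cyclooctene lactone (C8 dithiane)
Conditions: TBSOTf, 2,6-lutidine, CH2Cl2, −78 °C
Reagents that add atoms: tert-butyldimethylsilyl triflate (TBSOTf), CC(C)(C)[Si](C)(C)OS(=O)(=O)C(F)(F)F
Why: Silylation of the hindered secondary alcohol; protection also prevents a transannular hemiketal with the C8 ketone that is unmasked next.

Step 12
Reactants: 17 silyl ether dithiane
Product: 18 3β-(TBSO)-8-oxo cyclooctene lactone
Conditions: MeI, CaCO3, MeCN/H2O, 45 °C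
Reagents that add atoms: water, O
Why: Alkylative hydrolysis of the dithiane under nearly neutral conditions should release the C8 ketone without E1cB loss of the β-acyloxy group (C6–O) and without touching the silyl ether.

Step 13
Reactants: 18 eight-membered ketone
Product: 20 C8=C1 TBS enol ether of 18 (3β-OTBS; lactone intact), via bis-silyl ketene acetal 19 (not isolated)
Conditions: 18 added to LDA (2.4 equiv), THF, −78 °C; TBSCl, HMPA, −78 to 0 °C; pH 5 aqueous work-up
Reagents that add atoms: tert-butyldimethylsilyl chloride (TBSCl), CC(C)(C)[Si](C)(C)Cl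
Why: Kinetic deprotonation with LDA should take the unhindered C1 methylene of the ketone (not the tertiary C7–H) together with the lactone C11–H; O-silylation then gives the C8=C1 silyl enol ether plus a lactone ketene silyl acetal, and only the latter is hydrolysed on mildly acidic work-up.

Step 14
Reactants: 21 but-2-ynoic acid; 22 allyl alcohol
Product: 23 allyl but-2-ynoate
Conditions: DCC, DMAP (cat.), CH2Cl2, 0 °C
Reagents that add atoms: none
Why: Steglich esterification should give the ynoate whose allyl ester can later be removed under neutral Pd(0) conditions.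

Step 15
Reactants: 20 eight-membered TBS enol ether; 23 allyl but-2-ynoate
Product: 25 allyl 3β,8-bis(TBSO)-13-norgermacra-1(10)E,4Z,8-trien-6α,12-olide-9-carboxylate, via cyclobutene 24 (not isolated)
Conditions: 23, Tf2NH (cat.), CH2Cl2, −78 to −40 °C; Et3N; then toluene, 80 °C
Reagents that add atoms: none
Why: Silyl triflimide (from Tf2NH and 20) activates the ynoate, the enol ether carbon C1 adds to its β-carbon C10 (Mukaiyama–Michael) and the silyl allenoate closes onto the C8 oxocarbenium ion (4-exo-trig) to give the cis-fused 8-siloxybicyclo[6.2.0]dec-9-ene 24; warming opens the cyclobutene by conrotatory 4π electrocyclisation, which cleaves C8–C1 and turns the cyclooctane into the cyclodeca-1,3-diene 25. The closest known reactions are the Brønsted- or Lewis-acid-catalysed [2+2] of cyclic silyl enol ethers with propiolic esters and the thermal two-carbon ring expansion of the resulting siloxycyclobutenes. Only the four-membered ring is closed (stepwise polar [2+2], regiochemistry fixed by the enol ether/ynoate polarity); the ten-membered ring arises by ring opening. No sp3 stereocentre is created (C1 and C8 of 24 become sp2 again, so both facial isomers of 24 converge); the new stereo element is the C1=C10 geometry, set by torquoselectivity: the donor OTBS on C8 rotates outward and, because C7 and C2 are cis on the cyclobutene, C7 turns inward and C2 outward, which places C2 trans to C9 (1(10)E) with only H-1 pointing inward. The step needs chemoselectivity for the enol ether over the lactone, the silyl ether and the C4=C5 olefin (only the enol ether is nucleophilic enough) and a temperature low enough to avoid Cope rearrangement of the 1(10),4-diene, which the 4Z geometry also disfavours.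

Step 16
Reactants: 25 ring-expanded siloxydiene ester
Product: 27 3β-(TBSO)-8-oxo-13-norgermacra-1(10)E,4Z-dien-6α,12-olide, via β-keto allyl ester 26 (not isolated)
Conditions: TBAF/AcOH (1:1), THF, −20 °C; then Pd(OAc)2 (cat.), PPh3, HCO2H, Et3N, THF, rt
Reagents that add atoms: none
Why: Fluoride should cleave the enol silane (a vinylogous silyl ester) much faster than the alkyl TBS ether, and Tsuji–Trost deallylation of the allyl β-keto ester with formate then triggers decarboxylation at room temperature; the terminal allyl ester ionises far faster than the hindered endocyclic C6 allylic lactone, and C9 protonation leaves the 1(10)E olefin unconjugated.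

Step 17
Reactants: 27 ten-membered ketone
Product: 28 8β-hydroxy-3β-(TBSO)-13-norgermacra-1(10)E,4Z-dien-6α,12-olide
Conditions: (S)-Me-CBS, catecholborane, toluene–CH2Cl2, −40 °C
Reagents that add atoms: none
Why: CBS reduction: with the branched C7 as the large and C9H2 as the small substituent, the (S)-catalyst should deliver hydride to the α face and give the (8R) 8β-alcohol, while catecholborane leaves the olefins and the lactone alone.

Step 18
Reactants: 29 methyl angelate
Product: 30 (Z)-2-methylbut-2-en-1-ol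
Conditions: DIBAL-H, CH2Cl2, −78 to 0 °C
Reagents that add atoms: none
Why: DIBAL 1,2-reduction of the enoate should give the allylic alcohol with the Z geometry retained.

Step 19
Reactants: 30 (Z)-2-methylbut-2-en-1-ol
Product: 31 [(2R,3S)-2,3-dimethyloxiran-2-yl]methanol
Conditions: Ti(Oi-Pr)4 (cat.), D-(−)-diethyl tartrate (cat.), t-BuOOH, 4 Å MS, CH2Cl2, −20 °C
Reagents that add atoms: tert-butyl hydroperoxide, CC(C)(C)OO
Why: Sharpless asymmetric epoxidation: D-(−)-tartrate should direct oxygen to the face that gives the (2R,3S)-epoxy alcohol, and the Z olefin translates into the cis relation of C1 and the C3 methyl.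

Step 20
Reactants: 31 epoxy alcohol
Product: 32 (2S,3S)-2,3-dimethyloxirane-2-carboxylic acid
Conditions: RuCl3·xH2O (cat.), NaIO4, CCl4–MeCN–H2O, rt
Reagents that add atoms: sodium periodate (terminal oxidant), [Na+].[O-]I(=O)(=O)=O; water (carboxyl oxygen via the aldehyde hydrate), O
Why: Catalytic RuO4 oxidation of the primary alcohol should give the acid without opening the trisubstituted epoxide; the descriptor at C2 changes to S only because the CIP priorities change.

Step 21
Reactants: 28 8β-alcohol; 32 (2S,3S)-2,3-dimethyloxirane-2-carboxylic acid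
Product: 34 8β-[(2S,3S)-2,3-dimethyloxirane-2-carbonyloxy]-3β-(TBSO)-13-norgermacra-1(10)E,4Z-dien-6α,12-olide, via mixed anhydride 33 (not isolated)
Conditions: 32, 2,4,6-trichlorobenzoyl chloride, Et3N, THF, rt; then 28, DMAP, toluene, rt
Reagents that add atoms: none
Why: Yamaguchi esterification through the mixed anhydride should acylate the hindered C8 alcohol with retention; the acid has no α-hydrogen, so it cannot epimerise.

Step 22
Reactants: 34 C8 ester lactone
Product: 38 8β-[(2S,3S)-2,3-dimethyloxirane-2-carbonyloxy]-3β-(TBSO)germacra-1(10)E,4Z,11(13)-trien-6α,12-olide, via lithium enolate 35 (not isolated), via Mannich base 36 (not isolated), via ammonium iodide 37 (not isolated)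
Conditions: LDA (1.1 equiv), THF, −78 °C; CH2=NMe2+ I−, −78 to 0 °C; MeI, MeOH, rt; aq NaHCO3, EtOAc, rt
Reagents that add atoms: Eschenmoser's salt (N,N-dimethylmethyleneiminium iodide), C=[N+](C)C.[I-]
Why: α-Methylenation by Mannich reaction: the lactone is the only enolisable carbonyl (the epoxy ester has no α-H), so its enolate should be aminomethylated at C11, and quaternisation followed by E1cB elimination installs C11=C13.

Step 23
Reactants: 38 α-methylene lactone silyl ether
Product: 39 8β-[(2S,3S)-2,3-dimethyloxirane-2-carbonyloxy]-3β-hydroxygermacra-1(10)E,4Z,11(13)-trien-6α,12-olide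
Conditions: HF·pyridine, pyridine, THF, 0 °C to rt
Reagents that add atoms: none
Why: Buffered HF·pyridine should remove the secondary TBS ether under conditions too mild for epoxy-ester opening or transannular cyclisation of the diene.

Step 24
Reactants: 39 C3 alcohol
Product: 40 8β-[(2S,3S)-2,3-dimethyloxirane-2-carbonyloxy]-3β-(isobutyryloxy)germacra-1(10)E,4Z,11(13)-trien-6α,12-olide
Conditions: i-PrCOCl, pyridine, DMAP (cat.), CH2Cl2, 0 °C
Reagents that add atoms: isobutyryl chloride, CC(C)C(Cl)=O
Why: DMAP-catalysed acylation of the only free hydroxyl (C3) with retention of configuration.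

Step 25
Reactants: 40 diester trienolide
Product: 41 CNP0117882.1 (1β,10α-epoxy-3β-isobutyryloxy-8β-[(2S,3S)-2,3-dimethyloxirane-2-carbonyloxy]germacra-4Z,11(13)-dien-6α,12-olide)
Conditions: mCPBA (1.05 equiv), CH2Cl2, −20 °C
Reagents that add atoms: 3-chloroperbenzoic acid (mCPBA), OOC(=O)c1cccc(Cl)c1
Why: Prilezhaev epoxidation should occur only at the electron-rich C1=C10 olefin (C4=C5 is deactivated by two allylic acyloxy groups, C11=C13 is conjugated) and from the peripheral face of the conformer with C14 β, giving the trans 1β,10α-epoxide stereospecifically from the E olefin.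

**Compound list**

1 | 1,3-dithiane | C1CSCSC1 | starting material
2 | 2-(2-bromoethyl)-1,3-dioxolane | BrCCC1OCCO1 | starting material
3 | 2-lithio-1,3-dithiane | [Li]C1SCCCS1 | intermediate
4 | 2-[2-(1,3-dioxolan-2-yl)ethyl]-1,3-dithiane | C1CSC(CCC2OCCO2)SC1 | intermediate
5 | (S)-5-(hydroxymethyl)furan-2(5H)-one | OC[C@H]1OC(=O)C=C1 | starting material
6 | (S)-5-[(tert-butyldiphenylsilyloxy)methyl]furan-2(5H)-one | CC(C)(C)[Si](c1ccccc1)(c1ccccc1)OC[C@H]1OC(=O)C=C1 | intermediate
7 | 2-lithio-2-[2-(1,3-dioxolan-2-yl)ethyl]-1,3-dithiane | [Li]C1(CCC2OCCO2)SCCCS1 | intermediate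
8 | lithium enolate (C11=C12–OLi) of lactone 9 | C1=C(O[Li])O[C@H](CO[Si](c2ccccc2)(c2ccccc2)C(C)(C)C)[C@H]1C1(CCC2OCCO2)SCCCS1 | intermediate
9 | (4S,5S)-5-[(tert-butyldiphenylsilyloxy)methyl]-4-{2-[2-(1,3-dioxolan-2-yl)ethyl]-1,3-dithian-2-yl}dihydrofuran-2(3H)-one (4,5-trans) | C1C(=O)O[C@H](CO[Si](c2ccccc2)(c2ccccc2)C(C)(C)C)[C@H]1C1(CCC2OCCO2)SCCCS1 | intermediate
10 | (4S,5S)-4-{2-[2-(1,3-dioxolan-2-yl)ethyl]-1,3-dithian-2-yl}-5-(hydroxymethyl)dihydrofuran-2(3H)-one | C1C(=O)O[C@H](CO)[C@H]1C1(CCC2OCCO2)SCCCS1 | intermediate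
11 | (2S,3S)-3-{2-[2-(1,3-dioxolan-2-yl)ethyl]-1,3-dithian-2-yl}-5-oxotetrahydrofuran-2-carbaldehyde | C1C(=O)O[C@H](C=O)[C@H]1C1(CCC2OCCO2)SCCCS1 | intermediate
12 | (4S,5S)-4-{2-[2-(1,3-dioxolan-2-yl)ethyl]-1,3-dithian-2-yl}-5-[(Z)-2-iodoprop-1-en-1-yl]dihydrofuran-2(3H)-one | C1C(=O)O[C@H](/C=C(/C)I)[C@H]1C1(CCC2OCCO2)SCCCS1 | intermediate
13 | 3-{2-[(2S,3S)-2-((Z)-2-iodoprop-1-en-1-yl)-5-oxotetrahydrofuran-3-yl]-1,3-dithian-2-yl}propanal | C1C(=O)O[C@H](/C=C(/C)I)[C@H]1C1(CCC=O)SCCCS1 | intermediate
14 | cyclooctene lactone: carbocycle C1–C8 closed by the C1–C8 bond, 3-OH (both epimers), 4-methyl, 4Z, C8 as 1,3-dithiane, γ-lactone O–C12(=O)–C11H2 from O-6α to C7 (H-6β, H-7α) | C1C(=O)O[C@@H]2/C=C(/C)C(O)CCC3(SCCCS3)[C@@H]12 | intermediate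
15 | 3-oxo analogue of 14 (cis-cyclooctenone; C8 dithiane) | C1C(=O)O[C@@H]2/C=C(/C)C(=O)CCC3(SCCCS3)[C@@H]12 | intermediate
16 | (3S)-3β-hydroxy cyclooctene lactone (C8 dithiane) | C1C(=O)O[C@@H]2/C=C(/C)[C@@H](O)CCC3(SCCCS3)[C@@H]12 | intermediate
17 | 3β-(tert-butyldimethylsilyloxy) cyclooctene lactone (C8 dithiane) | C1C(=O)O[C@@H]2/C=C(/C)[C@@H](O[Si](C)(C)C(C)(C)C)CCC3(SCCCS3)[C@@H]12 | intermediate
18 | 3β-(TBSO)-8-oxo cyclooctene lactone | C1C(=O)O[C@@H]2/C=C(/C)[C@@H](O[Si](C)(C)C(C)(C)C)CCC(=O)[C@@H]12 | intermediate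
19 | bis-silyl intermediate: C8=C1 TBS enol ether and C11=C12 lactone ketene TBS acetal | C1=C(O[Si](C)(C)C(C)(C)C)O[C@@H]2/C=C(/C)[C@@H](O[Si](C)(C)C(C)(C)C)C/C=C(/O[Si](C)(C)C(C)(C)C)[C@@H]12 | intermediate
20 | C8=C1 TBS enol ether of 18 (ring-cis; 3β-OTBS; lactone intact) | C1C(=O)O[C@@H]2/C=C(/C)[C@@H](O[Si](C)(C)C(C)(C)C)C/C=C(/O[Si](C)(C)C(C)(C)C)[C@@H]12 | intermediate
21 | but-2-ynoic acid | CC#CC(=O)O | starting material
22 | allyl alcohol | C=CCO | starting material
23 | allyl but-2-ynoate | CC#CC(=O)OCC=C | intermediate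
24 | cis-fused 8-(TBSO)bicyclo[6.2.0]dec-9-ene: cyclobutene C8(OTBS)–C9(CO2allyl)=C10(CH3)–C1H on the lactone-fused cyclooctene (both facial isomers) | C1C(=O)O[C@@H]2/C=C(/C)[C@@H](O[Si](C)(C)C(C)(C)C)CC3C(C)=C(C(=O)OCC=C)C3(O[Si](C)(C)C(C)(C)C)[C@@H]12 | intermediate
25 | allyl 3β,8-bis(TBSO)-13-norgermacra-1(10)E,4Z,8-trien-6α,12-olide-9-carboxylate | C1C(=O)O[C@@H]2/C=C(/C)[C@@H](O[Si](C)(C)C(C)(C)C)C/C=C(\C)/C(C(=O)OCC=C)=C(/O[Si](C)(C)C(C)(C)C)[C@@H]12 | intermediate
26 | allyl 3β-(TBSO)-8-oxo-13-norgermacra-1(10)E,4Z-dien-6α,12-olide-9-carboxylate (C9 epimers/enol) | C1C(=O)O[C@@H]2/C=C(/C)[C@@H](O[Si](C)(C)C(C)(C)C)C/C=C(\C)C(C(=O)OCC=C)C(=O)[C@@H]12 | intermediate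
27 | 3β-(TBSO)-8-oxo-13-norgermacra-1(10)E,4Z-dien-6α,12-olide | C1C(=O)O[C@@H]2/C=C(/C)[C@@H](O[Si](C)(C)C(C)(C)C)C/C=C(\C)CC(=O)[C@@H]12 | intermediate
28 | 8β-hydroxy-3β-(TBSO)-13-norgermacra-1(10)E,4Z-dien-6α,12-olide | C1C(=O)O[C@@H]2/C=C(/C)[C@@H](O[Si](C)(C)C(C)(C)C)C/C=C(\C)C[C@@H](O)[C@@H]12 | intermediate
29 | methyl angelate (methyl (Z)-2-methylbut-2-enoate) | C/C=C(/C)C(=O)OC | starting material
30 | (Z)-2-methylbut-2-en-1-ol | C/C=C(/C)CO | intermediate
31 | [(2R,3S)-2,3-dimethyloxiran-2-yl]methanol | OC[C@@]1(C)O[C@H]1C | intermediate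
32 | (2S,3S)-2,3-dimethyloxirane-2-carboxylic acid | OC(=O)[C@@]1(C)O[C@H]1C | intermediate
33 | (2S,3S)-2,3-dimethyloxirane-2-carboxylic 2,4,6-trichlorobenzoic anhydride | O=C(OC(=O)[C@@]1(C)O[C@H]1C)c1c(Cl)cc(Cl)cc1Cl | intermediate
34 | 8β-[(2S,3S)-2,3-dimethyloxirane-2-carbonyloxy]-3β-(TBSO)-13-norgermacra-1(10)E,4Z-dien-6α,12-olide | C1C(=O)O[C@@H]2/C=C(/C)[C@@H](O[Si](C)(C)C(C)(C)C)C/C=C(\C)C[C@@H](OC(=O)[C@@]3(C)O[C@H]3C)[C@@H]12 | intermediate
35 | lithium enolate (C11=C12–OLi) of 34 | C1=C(O[Li])O[C@@H]2/C=C(/C)[C@@H](O[Si](C)(C)C(C)(C)C)C/C=C(\C)C[C@@H](OC(=O)[C@@]3(C)O[C@H]3C)[C@@H]12 | intermediate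
36 | 13-(dimethylamino)-11,13-dihydro Mannich base of 38 (C11 epimers) | CN(C)CC1C(=O)O[C@@H]2/C=C(/C)[C@@H](O[Si](C)(C)C(C)(C)C)C/C=C(\C)C[C@@H](OC(=O)[C@@]3(C)O[C@H]3C)[C@@H]12 | intermediate
37 | 13-(trimethylammonio) iodide derived from 36 | C[N+](C)(C)CC1C(=O)O[C@@H]2/C=C(/C)[C@@H](O[Si](C)(C)C(C)(C)C)C/C=C(\C)C[C@@H](OC(=O)[C@@]3(C)O[C@H]3C)[C@@H]12.[I-] | intermediate
38 | 8β-[(2S,3S)-2,3-dimethyloxirane-2-carbonyloxy]-3β-(TBSO)germacra-1(10)E,4Z,11(13)-trien-6α,12-olide | C=C1C(=O)O[C@@H]2/C=C(/C)[C@@H](O[Si](C)(C)C(C)(C)C)C/C=C(\C)C[C@@H](OC(=O)[C@@]3(C)O[C@H]3C)[C@@H]12 | intermediate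
39 | 8β-[(2S,3S)-2,3-dimethyloxirane-2-carbonyloxy]-3β-hydroxygermacra-1(10)E,4Z,11(13)-trien-6α,12-olide | C=C1C(=O)O[C@@H]2/C=C(/C)[C@@H](O)C/C=C(\C)C[C@@H](OC(=O)[C@@]3(C)O[C@H]3C)[C@@H]12 | intermediate
40 | 8β-[(2S,3S)-2,3-dimethyloxirane-2-carbonyloxy]-3β-(isobutyryloxy)germacra-1(10)E,4Z,11(13)-trien-6α,12-olide | C=C1C(=O)O[C@@H]2/C=C(/C)[C@@H](OC(=O)C(C)C)C/C=C(\C)C[C@@H](OC(=O)[C@@]3(C)O[C@H]3C)[C@@H]12 | intermediate
41 | CNP0117882.1: 1β,10α-epoxy-3β-isobutyryloxy-8β-[(2S,3S)-2,3-dimethyloxirane-2-carbonyloxy]germacra-4Z,11(13)-dien-6α,12-olide (1R,3S,6R,7R,8R,10R) | C=C1C(=O)O[C@@H]2/C=C(/C)[C@@H](OC(=O)C(C)C)C[C@H]3O[C@]3(C)C[C@@H](OC(=O)[C@@]3(C)O[C@H]3C)[C@@H]12 | target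

**Step count and risks**

Total steps: 25. Longest linear sequence: 20 steps (5 → 41 through steps 2–13, 15–17 and 21–25; the sequence from 1 through step 1 is equally long).

Steps most likely to fail:

Step 15 (key step). The β-methyl group makes allyl but-2-ynoate a sluggish acceptor, so protodesilylation of the enol ether or an open-chain Mukaiyama–Michael adduct may outrun cyclobutene closure. The fallback is the acid-free enamine–acetylenic ester ring expansion, which sets out from ketone 18: condensation with pyrrolidine (cat. TsOH, 4 Å MS, benzene) should give the less substituted C8=C1 pyrrolidine enamine F1. Heating F1 with 23 in dioxane should give, by thermal [2+2] and conrotatory opening with the amino group outward, the ring-expanded 8-pyrrolidinyl dienamine ester F2. Mild hydrolysis of F2 with aqueous acetic acid comes back to the route at the β-keto allyl ester 26, which is decarboxylated as in the second stage of step 16.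

Step 17. Hydride delivery may show poor facial selectivity, because the preferred conformer of the flexible ten-membered ketone can override the catalyst and expose the β face. The fallback corrects C8 at the ester-forming stage: it sets out from 27, whose substrate-controlled reduction (NaBH4, CeCl3, MeOH, −78 °C) would give the 8α-alcohol F3. Mitsunobu esterification of F3 with acid 32 (PPh3, DIAD, toluene) proceeds with inversion at C8 and comes back to the route at ester 34.

Step 25. The epoxidation may show poor facial selectivity if the ring reacts through the conformer with C14 α, which would deliver oxygen to the wrong face of C1=C10. The fallback inverts the facial outcome through a halohydrin: it sets out from 40, where NBS in aqueous DME forms the bromonium ion on that same reactive face and water opens it anti at the tertiary C10, giving the 1α-bromo-10α-hydroxy bromohydrin F4. K2CO3 in acetone then closes the oxirane with inversion at C1 and comes back to the route at the target 41.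

Further compounds
F1 | step 15 | C8=C1 pyrrolidine enamine of ketone 18 | C1C(=O)O[C@@H]2/C=C(/C)[C@@H](O[Si](C)(C)C(C)(C)C)C/C=C(/N3CCCC3)[C@@H]12
F2 | step 15 | allyl 8-(pyrrolidin-1-yl)-3β-(TBSO)-13-norgermacra-1(10)E,4Z,8-trien-6α,12-olide-9-carboxylate | C1C(=O)O[C@@H]2/C=C(/C)[C@@H](O[Si](C)(C)C(C)(C)C)C/C=C(\C)/C(C(=O)OCC=C)=C(/N3CCCC3)[C@@H]12
F3 | step 17 | 8α-hydroxy-3β-(TBSO)-13-norgermacra-1(10)E,4Z-dien-6α,12-olide | C1C(=O)O[C@@H]2/C=C(/C)[C@@H](O[Si](C)(C)C(C)(C)C)C/C=C(\C)C[C@H](O)[C@@H]12
F4 | step 25 | 1α-bromo-10α-hydroxy bromohydrin of 40 | C=C1C(=O)O[C@@H]2/C=C(/C)[C@@H](OC(=O)C(C)C)C[C@H](Br)[C@@](O)(C)C[C@@H](OC(=O)[C@@]3(C)O[C@H]3C)[C@@H]12
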